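**Plan** (halimane numbering: ring A = C1–C5 and C10; ring B = C5–C10; C17 is the methyl on C8, C20 the methyl on C9, C11–C16 the side chain)

1. Retrosynthetic cuts: the glyceryl ester C–O bond; C8–C17, taken back to a C8 ketone; C9–C11 (side chain, by dienolate alkylation); C5–C6 and C7–C8 of ring B together in a [4+2] event; C9–C10 (Pd coupling onto ring A).
2. Enabling feature: with C8 at the ketone level and C9 still trigonal, the ring A bond C5=C10 and the exocyclic C9=C8(OMe)(OSi) form a 1,1-dioxygenated diene whose termini are exactly C5 and C8; an acrylate supplies C6–C7.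
3. Forward order: ring A (4,4-dimethylcyclohexenone) → propanoate on C10 → Diels–Alder closes ring B → C7 ester removed → reductive alkylation installs the side chain at C9 and the C1=C10 alkene at once → C8 methylenation and hydrogenation → glyceride.
4. Stereochemistry: a temporary C1 silyloxy centre (CBS reduction) directs C5; C9 arises by axial alkylation syn to H5; C8 by hydrogenation anti to the axial side chain; C13 comes from (R)-monomethyl 3-methylglutarate.
5. Helpers and their removal: C1 silyloxy (step 9), C7 allyl ester (step 6), C8 oxygen (steps 10–11), benzylidene acetal (step 14).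

Key step: step 5

Remark: the double-bond geometry of the ketene acetal 9 and the configurations at C7 and C8 of 10–12 are not controlled and do not matter, because these centres later become trigonal or CH2.

**Step 1**
Reactants: 1 4,4-dimethylcyclohex-2-en-1-one
Product: 2 2-iodo-4,4-dimethylcyclohex-2-en-1-one
Conditions: I2, pyridine, CH2Cl2, 0 °C to rt
Reagents that add atoms: iodine, II
Why: α-iodination of a cyclic enone by pyridine addition, iodination of the enolate and elimination (Baylis–Hillman-type sequence) marks C10 for coupling and fixes the ring A double bond between C10 and C5.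

**Step 2**
Reactants: 2 2-iodo-4,4-dimethylcyclohex-2-en-1-one
Product: 3 (1S)-2-iodo-4,4-dimethylcyclohex-2-en-1-ol
Conditions: (R)-2-methyl-CBS-oxazaborolidine (10 mol %), BH3·SMe2, THF, −20 °C; aqueous work-up
Reagents that add atoms: none
Why: Corey–Bakshi–Shibata reduction, in which the iodovinyl arm acts as the large group, so the (R)-catalyst should give the (1S)-alcohol that serves as a temporary stereocentre at C1.

**Step 3**
Reactants: 3 (1S)-2-iodo-4,4-dimethylcyclohex-2-en-1-ol
Product: 4 tert-butyl{[(1S)-2-iodo-4,4-dimethylcyclohex-2-en-1-yl]oxy}dimethylsilane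
Conditions: TBSCl, imidazole, DMF, rt
Reagents that add atoms: tert-butyldimethylsilyl chloride, CC(C)(C)[Si](C)(C)Cl
Why: standard silylation of a secondary allylic alcohol gives a group that survives LDA and heat and later serves as the leaving group at C1.

**Step 4**
Reactants: 4 tert-butyl{[(1S)-2-iodo-4,4-dimethylcyclohex-2-en-1-yl]oxy}dimethylsilane; 5 methyl 2-bromopropanoate
Product: 6 methyl 2-[(6S)-6-(tert-butyldimethylsilyloxy)-3,3-dimethylcyclohex-1-en-1-yl]propanoate
Conditions: Zn dust (activated), 5, THF, rt; then 4, Pd(dba)2 (5 mol %), P(t-Bu)3 (5 mol %), THF, rt to 50 °C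
Reagents that add atoms: none
Why: Negishi-type coupling of a Reformatsky zinc ester enolate with an alkenyl iodide (α-alkenylation of an ester) forms the C9–C10 bond; the new CH(CH3) centre is uncontrolled and becomes trigonal in step 5.

**Step 5**
Reactants: 6 methyl 2-[(6S)-6-(tert-butyldimethylsilyloxy)-3,3-dimethylcyclohex-1-en-1-yl]propanoate; 7 allyl acrylate
Product: 11 allyl (4aS,8S)-8-(tert-butyldimethylsilyloxy)-1,5,5-trimethyl-2-oxo-2,3,4,4a,5,6,7,8-octahydronaphthalene-3-carboxylate, via lithium dienolate 8 (not isolated), via vinylketene silyl acetal 9 (not isolated), via cycloadduct 10 (not isolated)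
Conditions: LDA, THF, −78 °C; TBSCl, DMPU, −78 °C to rt; solvent exchange to toluene, 7 (3 equiv), BHT (trace), 90 °C; then 0.5 M HCl, THF, 0 °C
Reagents that add atoms: none
Why: Deprotonation at C9 and O-silylation turn the ester into the electron-rich diene C5=C10–C9(CH3)=C8(OMe)(OTBS), which should add the acrylate in a thermal, concerted but asynchronous [4+2] cycloaddition of normal electron demand, after which mild acid collapses the mixed ketal at C8 to the ketone. The closest known reaction type is the Diels–Alder reaction of vinylketene silyl acetals (1,1-dioxygenated dienes) with acrylates, whose ionic counterpart is the Michael–Dieckmann annulation. Ring B closes by intermolecular suprafacial [4+2] addition: the diene termini C5 and C8 bond to C6 and C7 of the dienophile and the C9=C10 double bond appears inside the new ring. C5 is the only lasting new stereocentre; allylic 1,3-strain with the C9 substituents holds the C1 silyloxy group pseudoaxial on ring A, so C6 should enter on the opposite face of C5, while the centres at C7 and C8 are erased by enolisation and ketal hydrolysis. The step needs ortho regioselectivity, secured because the largest HOMO coefficient lies at C5 (remote from the oxygens) and pairs with the acrylate β-carbon so that the ester lands on C7 next to C8, and it needs facial selectivity at C5, secured by the C1 stereocentre.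

**Step 6**
Reactants: 11 allyl (4aS,8S)-8-(tert-butyldimethylsilyloxy)-1,5,5-trimethyl-2-oxo-2,3,4,4a,5,6,7,8-octahydronaphthalene-3-carboxylate
Product: 13 (4aS,8S)-8-(tert-butyldimethylsilyloxy)-1,5,5-trimethyl-4,4a,5,6,7,8-hexahydronaphthalen-2(3H)-one, via β-keto acid 12 (not isolated)
Conditions: Pd(OAc)2 (5 mol %), PPh3, HCO2H, Et3N, THF, rt
Reagents that add atoms: none
Why: palladium-catalysed deallylation of an allyl β-keto ester with formate as hydride source (Tsuji conditions), followed by spontaneous decarboxylation, removes the activating ester at C7 under near-neutral conditions that spare the allylic silyl ether.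

**Step 7**
Reactants: 14 (3R)-5-methoxy-3-methyl-5-oxopentanoic acid
Product: 15 methyl (3R)-5-hydroxy-3-methylpentanoate
Conditions: BH3·SMe2, THF, 0 °C to rt; aqueous work-up; used crude
Reagents that add atoms: none
Why: chemoselective borane reduction of a carboxylic acid beside an ester leaves the stereocentre (the future C13) untouched.

**Step 8**
Reactants: 15 methyl (3R)-5-hydroxy-3-methylpentanoate
Product: 16 methyl (3S)-5-iodo-3-methylpentanoate
Conditions: I2, PPh3, imidazole, CH2Cl2, 0 °C
Reagents that add atoms: iodine, II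
Why: Appel-type iodination of a primary alcohol; the descriptor changes to S only through the priority rules.

**Step 9**
Reactants: 13 (4aS,8S)-8-(tert-butyldimethylsilyloxy)-1,5,5-trimethyl-4,4a,5,6,7,8-hexahydronaphthalen-2(3H)-one; 16 methyl (3S)-5-iodo-3-methylpentanoate
Product: 18 methyl (3R)-3-methyl-5-[(1S,4aS)-1,5,5-trimethyl-2-oxo-1,2,3,4,4a,5,6,7-octahydronaphthalen-1-yl]pentanoate, via lithium dienolate 17 (not isolated)
Conditions: Li, NH3(l), THF, −78 °C; isoprene; NH3 evaporated; 16, DMPU, THF, −78 °C to rt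
Reagents that add atoms: none
Why: dissolving-metal reduction of the enone puts a carbanion on C10 that expels the pseudoaxial silyloxide from C1 (vinylogous reductive cleavage), giving the C8–C9–C10–C1 dienolate regiospecifically, and its C-alkylation at C9 (the reductive/deconjugative alkylation manifold of octalones) creates the quaternary centre and leaves the C1=C10 double bond, the iodide entering axially on the ring B face syn to H5 through a chair-like transition state with C4 equatorial.

**Step 10**
Reactants: 18 methyl (3R)-3-methyl-5-[(1S,4aS)-1,5,5-trimethyl-2-oxo-1,2,3,4,4a,5,6,7-octahydronaphthalen-1-yl]pentanoate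
Product: 19 methyl (3R)-3-methyl-5-[(1R,4aS)-1,5,5-trimethyl-2-methylidene-1,2,3,4,4a,5,6,7-octahydronaphthalen-1-yl]pentanoate
Conditions: Zn, CH2Br2, TiCl4 (reagent preformed in THF), CH2Cl2, 0 °C to rt
Reagents that add atoms: dibromomethane, BrCBr
Why: Lombardo methylenation converts hindered, enolisable ketones into methylene compounds without attacking esters, and here brings in C17.

**Step 11**
Reactants: 19 methyl (3R)-3-methyl-5-[(1R,4aS)-1,5,5-trimethyl-2-methylidene-1,2,3,4,4a,5,6,7-octahydronaphthalen-1-yl]pentanoate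
Product: 20 methyl (3R)-3-methyl-5-[(1R,2R,4aS)-1,2,5,5-tetramethyl-1,2,3,4,4a,5,6,7-octahydronaphthalen-1-yl]pentanoate
Conditions: H2 (3 atm), RhCl(PPh3)3 (10 mol %), benzene/EtOH, rt
Reagents that add atoms: none
Why: homogeneous hydrogenation with RhCl(PPh3)3 should reduce the 1,1-disubstituted alkene much faster than the trisubstituted C1=C10 bond, and hydrogen should reach C8 from the ring B face opposite the axial C9 side chain, so that C17 ends equatorial, cis to the side chain and trans to C20.

**Step 12**
Reactants: 20 methyl (3R)-3-methyl-5-[(1R,2R,4aS)-1,2,5,5-tetramethyl-1,2,3,4,4a,5,6,7-octahydronaphthalen-1-yl]pentanoate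
Product: 21 (3R)-3-methyl-5-[(1R,2R,4aS)-1,2,5,5-tetramethyl-1,2,3,4,4a,5,6,7-octahydronaphthalen-1-yl]pentanoic acid
Conditions: LiOH·H2O, THF/MeOH/H2O, rt; then 1 M HCl to pH 3
Reagents that add atoms: lithium hydroxide, [Li+].[OH-]
Why: saponification of an unhindered methyl ester; no stereocentre is α to the carboxyl group.

**Step 13**
Reactants: 21 (3R)-3-methyl-5-[(1R,2R,4aS)-1,2,5,5-tetramethyl-1,2,3,4,4a,5,6,7-octahydronaphthalen-1-yl]pentanoic acid; 22 cis-2-phenyl-1,3-dioxan-5-ol
Product: 23 cis-2-phenyl-1,3-dioxan-5-yl (3R)-3-methyl-5-[(1R,2R,4aS)-1,2,5,5-tetramethyl-1,2,3,4,4a,5,6,7-octahydronaphthalen-1-yl]pentanoate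
Conditions: EDC·HCl, DMAP (cat.), CH2Cl2, 0 °C to rt
Reagents that add atoms: none
Why: Steglich esterification; the benzylidene acetal leaves only the secondary hydroxyl of glycerol free, so only the 2-acyl isomer can form.

**Step 14**
Reactants: 23 cis-2-phenyl-1,3-dioxan-5-yl (3R)-3-methyl-5-[(1R,2R,4aS)-1,2,5,5-tetramethyl-1,2,3,4,4a,5,6,7-octahydronaphthalen-1-yl]pentanoate
Product: 24 1,3-dihydroxypropan-2-yl (3R)-3-methyl-5-[(1R,2R,4aS)-1,2,5,5-tetramethyl-1,2,3,4,4a,5,6,7-octahydronaphthalen-1-yl]pentanoate
Conditions: B(OH)3, B(OMe)3, 100 °C; then H2O, rt; chromatography on boric-acid-treated silica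
Reagents that add atoms: none
Why: boric acid-mediated cleavage of the benzylidene acetal (the established procedure for 2-monoacylglycerols) frees the 1,3-diol without acid or base strong enough to cause 2→1 acyl migration or to protonate the C1=C10 double bond.

**Compound list**

1 | 4,4-dimethylcyclohex-2-en-1-one | CC1(C)CCC(=O)C=C1 | starting material
2 | 2-iodo-4,4-dimethylcyclohex-2-en-1-one | CC1(C)CCC(=O)C(I)=C1 | intermediate
3 | (1S)-2-iodo-4,4-dimethylcyclohex-2-en-1-ol | O[C@H]1CCC(C)(C)C=C1I | intermediate
4 | tert-butyl{[(1S)-2-iodo-4,4-dimethylcyclohex-2-en-1-yl]oxy}dimethylsilane | CC(C)(C)[Si](C)(C)O[C@H]1CCC(C)(C)C=C1I | intermediate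
5 | methyl 2-bromopropanoate (racemic) | COC(=O)C(C)Br | starting material
6 | methyl 2-[(6S)-6-(tert-butyldimethylsilyloxy)-3,3-dimethylcyclohex-1-en-1-yl]propanoate (both epimers at the propanoate α-carbon) | COC(=O)C(C)C1=CC(C)(C)CC[C@@H]1O[Si](C)(C)C(C)(C)C | intermediate
7 | allyl acrylate (prop-2-en-1-yl prop-2-enoate) | C=CC(=O)OCC=C | starting material
8 | lithium dienolate of 6 | [Li+].COC([O-])=C(C)C1=CC(C)(C)CC[C@@H]1O[Si](C)(C)C(C)(C)C | intermediate (not isolated)
9 | tert-butyl({1-methoxy-2-[(6S)-6-(tert-butyldimethylsilyloxy)-3,3-dimethylcyclohex-1-en-1-yl]prop-1-en-1-yl}oxy)dimethylsilane (double-bond geometry not defined) | COC(O[Si](C)(C)C(C)(C)C)=C(C)C1=CC(C)(C)CC[C@@H]1O[Si](C)(C)C(C)(C)C | intermediate (not isolated)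
10 | allyl (4aS,8S)-2-methoxy-2,8-bis(tert-butyldimethylsilyloxy)-1,5,5-trimethyl-2,3,4,4a,5,6,7,8-octahydronaphthalene-3-carboxylate (C2 and C3 not defined) | CC1=C2[C@@H](O[Si](C)(C)C(C)(C)C)CCC(C)(C)[C@@H]2CC(C(=O)OCC=C)C1(OC)O[Si](C)(C)C(C)(C)C | intermediate (not isolated)
11 | allyl (4aS,8S)-8-(tert-butyldimethylsilyloxy)-1,5,5-trimethyl-2-oxo-2,3,4,4a,5,6,7,8-octahydronaphthalene-3-carboxylate (C3 not defined, keto/enol mixture) | CC1=C2[C@@H](O[Si](C)(C)C(C)(C)C)CCC(C)(C)[C@@H]2CC(C(=O)OCC=C)C1=O | intermediate
12 | (4aS,8S)-8-(tert-butyldimethylsilyloxy)-1,5,5-trimethyl-2-oxo-2,3,4,4a,5,6,7,8-octahydronaphthalene-3-carboxylic acid | CC1=C2[C@@H](O[Si](C)(C)C(C)(C)C)CCC(C)(C)[C@@H]2CC(C(=O)O)C1=O | intermediate (not isolated)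
13 | (4aS,8S)-8-(tert-butyldimethylsilyloxy)-1,5,5-trimethyl-4,4a,5,6,7,8-hexahydronaphthalen-2(3H)-one | CC1=C2[C@@H](O[Si](C)(C)C(C)(C)C)CCC(C)(C)[C@@H]2CCC1=O | intermediate
14 | (3R)-5-methoxy-3-methyl-5-oxopentanoic acid ((R)-monomethyl 3-methylglutarate) | C[C@H](CC(=O)O)CC(=O)OC | starting material
15 | methyl (3R)-5-hydroxy-3-methylpentanoate | C[C@H](CCO)CC(=O)OC | intermediate
16 | methyl (3S)-5-iodo-3-methylpentanoate | C[C@H](CCI)CC(=O)OC | intermediate
17 | lithium (4aS)-1,5,5-trimethyl-3,4,4a,5,6,7-hexahydronaphthalen-2-olate | [Li+].[O-]C1=C(C)C2=CCCC(C)(C)[C@@H]2CC1 | intermediate (not isolated)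
18 | methyl (3R)-3-methyl-5-[(1S,4aS)-1,5,5-trimethyl-2-oxo-1,2,3,4,4a,5,6,7-octahydronaphthalen-1-yl]pentanoate | C[C@H](CC[C@@]1(C)C2=CCCC(C)(C)[C@@H]2CCC1=O)CC(=O)OC | intermediate
19 | methyl (3R)-3-methyl-5-[(1R,4aS)-1,5,5-trimethyl-2-methylidene-1,2,3,4,4a,5,6,7-octahydronaphthalen-1-yl]pentanoate | C[C@H](CC[C@@]1(C)C2=CCCC(C)(C)[C@@H]2CCC1=C)CC(=O)OC | intermediate
20 | methyl (3R)-3-methyl-5-[(1R,2R,4aS)-1,2,5,5-tetramethyl-1,2,3,4,4a,5,6,7-octahydronaphthalen-1-yl]pentanoate | C[C@H](CC[C@@]1(C)C2=CCCC(C)(C)[C@@H]2CC[C@H]1C)CC(=O)OC | intermediate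
21 | (3R)-3-methyl-5-[(1R,2R,4aS)-1,2,5,5-tetramethyl-1,2,3,4,4a,5,6,7-octahydronaphthalen-1-yl]pentanoic acid | C[C@H](CC[C@@]1(C)C2=CCCC(C)(C)[C@@H]2CC[C@H]1C)CC(=O)O | intermediate
22 | cis-2-phenyl-1,3-dioxan-5-ol (1,3-O-benzylideneglycerol) | O[C@H]1CO[C@@H](c2ccccc2)OC1 | starting material
23 | cis-2-phenyl-1,3-dioxan-5-yl (3R)-3-methyl-5-[(1R,2R,4aS)-1,2,5,5-tetramethyl-1,2,3,4,4a,5,6,7-octahydronaphthalen-1-yl]pentanoate | C[C@H](CC[C@@]1(C)C2=CCCC(C)(C)[C@@H]2CC[C@H]1C)CC(=O)O[C@H]1CO[C@@H](c2ccccc2)OC1 | intermediate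
24 | 1,3-dihydroxypropan-2-yl (3R)-3-methyl-5-[(1R,2R,4aS)-1,2,5,5-tetramethyl-1,2,3,4,4a,5,6,7-octahydronaphthalen-1-yl]pentanoate | C[C@H](CC[C@@]1(C)C2=CCCC(C)(C)[C@@H]2CC[C@H]1C)CC(=O)OC(CO)CO | target

**Step count**

Total: 14 steps. Longest linear sequence: 12 steps (steps 1–6 and 9–14); the iodide 16 is made in 2 steps (7 and 8).

**Steps most likely to fail**

Step 5. The cycloaddition may be slow at the diene terminus C5, which is flanked by the C4 gem-dimethyl group. The ketene acetal may instead transfer its silyl group and give a conjugate adduct without ring closure. Facial selectivity may erode, because in the ring A half-chair one C4 methyl is pseudoaxial on the face opposite to the silyloxy group. The fallback sets out from 6 and runs the union in two ionic stages. The ketene acetal 9, made as in step 5, is added to 7 under Sc(OTf)3 catalysis (CH2Cl2, −78 °C) in a vinylogous Mukaiyama–Michael reaction that needs no s-cis diene. After work-up this should give the open-chain diester methyl 2-[(2S,6S)-2-[3-oxo-3-(prop-2-enyloxy)propyl]-6-(tert-butyldimethylsilyloxy)-3,3-dimethylcyclohexylidene]propanoate F1, with C6 again trans to the silyloxy group. Dieckmann condensation (KOt-Bu, THF, 0 °C), in which the allyl ester enolate at C7 attacks the conjugated methyl ester at C8, then closes ring B and comes back to the route at 11.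

Step 9. Ammonia may protonate the C10 carbanion before silyloxide is lost, which would give the saturated ketone. The unactivated iodide may undergo O-alkylation or proton transfer instead of C-alkylation. The dienolate may attack the ester of 16, and the axial preference at C9 may be insufficient. The fallback sets out from 13 and separates the two events. Reductive removal of the γ-silyloxy group with SmI2 (THF/MeOH, −78 °C), followed by equilibration with DBU, should give the conjugated enone (4aS)-1,5,5-trimethyl-4,4a,5,6,7,8-hexahydronaphthalen-2(3H)-one F2. Its thermodynamic potassium dienolate (KOt-Bu, t-BuOH/THF), formed by deprotonation at the C1 methylene, is then alkylated at C9 with 16 in a classical deconjugative alkylation, and the route is rejoined at 18.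

Step 11. Hydrogenation of the hindered 1,1-disubstituted alkene may be sluggish. The exocyclic double bond may migrate into ring B, the C1=C10 bond may be partly reduced, and the two faces of C8 may be poorly discriminated. The fallback sets out from 19 and replaces hydrogenation by hydroboration. 9-BBN (THF, rt) should react only at the 1,1-disubstituted alkene, placing boron on C17 and hydrogen on C8 from the face opposite the axial side chain. Oxidation with NaBO3 should give the primary alcohol methyl (3R)-5-[(1R,2R,4aS)-2-(hydroxymethyl)-1,5,5-trimethyl-1,2,3,4,4a,5,6,7-octahydronaphthalen-1-yl]-3-methylpentanoate F3. Iodination (I2, PPh3, imidazole) gives methyl (3R)-5-[(1R,2R,4aS)-2-(iodomethyl)-1,5,5-trimethyl-1,2,3,4,4a,5,6,7-octahydronaphthalen-1-yl]-3-methylpentanoate F4, and radical reduction (Bu3SnH, AIBN, toluene, 80 °C) returns to the route at 20.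

**Further compounds**

F1 | step 5 | methyl 2-[(2S,6S)-2-[3-oxo-3-(prop-2-enyloxy)propyl]-6-(tert-butyldimethylsilyloxy)-3,3-dimethylcyclohexylidene]propanoate (double-bond geometry not defined) | COC(=O)C(C)=C1[C@@H](O[Si](C)(C)C(C)(C)C)CCC(C)(C)[C@@H]1CCC(=O)OCC=C
F2 | step 9 | (4aS)-1,5,5-trimethyl-4,4a,5,6,7,8-hexahydronaphthalen-2(3H)-one | CC1=C2CCCC(C)(C)[C@@H]2CCC1=O
F3 | step 11 | methyl (3R)-5-[(1R,2R,4aS)-2-(hydroxymethyl)-1,5,5-trimethyl-1,2,3,4,4a,5,6,7-octahydronaphthalen-1-yl]-3-methylpentanoate | C[C@H](CC[C@@]1(C)C2=CCCC(C)(C)[C@@H]2CC[C@H]1CO)CC(=O)OC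
F4 | step 11 | methyl (3R)-5-[(1R,2R,4aS)-2-(iodomethyl)-1,5,5-trimethyl-1,2,3,4,4a,5,6,7-octahydronaphthalen-1-yl]-3-methylpentanoate | C[C@H](CC[C@@]1(C)C2=CCCC(C)(C)[C@@H]2CC[C@H]1CI)CC(=O)OC
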